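**Retrosynthetic overview**

1. The target 25 comes from 24 by one neutral hydrogenolysis that removes eight benzyl ethers and two aryl chlorines. Benzyl is chosen over methyl because a Lewis-acid dealkylation would ionise the cis-configured benzylic ether carbon T-C2.
2. The strategy rests on this feature: each ring D (2,3-dihydrobenzofuran: O1, C2, C3, C3a–C7a, joined to tetrahydrofuran ring T through D-C4) is a resorcinol ring fused through one hydroxyl oxygen (O1) and the neighbouring ring carbon (C3a) onto the two alkene carbons (C2, C3) of a resveratrol unit. Cutting O1–C2 and C3–C3a in both rings D gives core tetraphenol 21 and two molecules of stilbene 23 (twofold anodic [3+2] annulation). A chlorine on the carbon between the two hydroxyls (later D-C7) leaves only the wanted ortho carbon open.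
3. Ring T of 21 comes from hemiketal 19 (hydride to the oxocarbenium ion sets T-C2), which comes from all-trans lactone 16. The T-C3 and T-C4 aryl groups enter by α-arylation and cuprate addition on butenolide 8, whose T-C5 centre comes from asymmetric transfer hydrogenation of keto acid 4.
4. Order of ring formation: γ-lactone (the later ring T), then ring T, then both rings D in one operation.

Key step: step 12

Remark: metal enolates, alkoxides and phenoxides are treated as salts of their numbered parent compounds and carry no number of their own; 1, 2, 9 and 22 are taken as commercial.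

**Route**

Step 1
Reactants: 1 1-(benzyloxy)-4-bromobenzene; 2 succinic anhydride
Product: 4 4-[4-(benzyloxy)phenyl]-4-oxobutanoic acid, via 4-(benzyloxy)phenylmagnesium bromide 3 (not isolated)
Conditions: Mg, THF, 40 °C; then added to 2 (1.5 equiv), THF, −78 → 0 °C; aq. HCl
Reagents that add atoms: none
Why: Grignard acylation by a cyclic anhydride should stop at the keto acid because the magnesium carboxylate formed on ring opening does not react further at low temperature with the anhydride in excess.

Step 2
Reactants: 4 4-[4-(benzyloxy)phenyl]-4-oxobutanoic acid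
Product: 6 (5R)-5-[4-(benzyloxy)phenyl]oxolan-2-one, via (R)-hydroxy acid 5 (not isolated)
Conditions: RuCl[(R,R)-TsDPEN](p-cymene) (1 mol %), HCO2H/Et3N (5:2), 40 °C; then aq. citric acid, toluene, 40 °C
Reagents that add atoms: none
Why: Noyori asymmetric transfer hydrogenation of the aryl ketone should set the carbinol centre (later T-C5) as R, the (R,R)-catalyst delivering hydride as it does to acetophenone with the CH2 chain in the place of methyl, and the γ-hydroxy acid lactonises on mild acidification.

Step 3
Reactants: 6 (5R)-5-[4-(benzyloxy)phenyl]oxolan-2-one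
Product: 8 (5R)-5-[4-(benzyloxy)phenyl]furan-2(5H)-one, via α-phenylselanyl lactone 7 (not isolated)
Conditions: LiN(SiMe3)2, THF, −78 °C; PhSeBr; then 30% H2O2, CH2Cl2, 0 °C
Reagents that add atoms: none
Why: enolate selenenylation followed by selenoxide syn-elimination should give the butenolide without any base present at the elimination stage, so the acidic benzylic C5–H keeps its R configuration.

Step 4
Reactants: 9 2-chlororesorcinol
Product: 10 2-chloro-1,3-bis(triisopropylsilyloxy)benzene
Conditions: i-Pr3SiCl, imidazole, DMF, 40 °C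
Reagents that add atoms: chlorotriisopropylsilane, CC(C)[Si](Cl)(C(C)C)C(C)C
Why: standard silylation of both phenols gives bulky silyl ethers that withstand organometallic reagents and BF3, shield the ring carbons next to oxygen, and can later be removed by fluoride beside benzyl ethers.

Step 5
Reactants: 10 2-chloro-1,3-bis(triisopropylsilyloxy)benzene
Product: 12 5-bromo-2-chloro-1,3-bis(triisopropylsilyloxy)benzene, via arylboronic pinacol ester 11 (not isolated)
Conditions: [Ir(OMe)(cod)]2 (1.5 mol %), 4,4′-di-tert-butyl-2,2′-bipyridine, B2pin2, THF, 80 °C; then CuBr2, MeOH/H2O, 80 °C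
Reagents that add atoms: copper dibromide, [Cu+2].[Br-].[Br-]
Why: sterically governed iridium-catalysed C–H borylation should take the only ring hydrogen not flanked by a silyloxy group (para to chlorine), and copper-mediated bromodeboronation in the same pot turns the boronate into the bromide.

Step 6
Reactants: 8 (5R)-5-[4-(benzyloxy)phenyl]furan-2(5H)-one; 12 5-bromo-2-chloro-1,3-bis(triisopropylsilyloxy)benzene
Product: 15 (4S,5R)-5-[4-(benzyloxy)phenyl]-4-[4-chloro-3,5-bis(triisopropylsilyloxy)phenyl]oxolan-2-one, via arylmagnesium bromide 13 (not isolated), via silyl ketene acetal 14 (not isolated)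
Conditions: 12, Mg, LiCl, THF, 25 °C; then CuBr·SMe2 (20 mol %), Me3SiCl, 8, THF, −78 °C; aq. NH4Cl
Reagents that add atoms: none
Why: copper-catalysed conjugate addition of the aryl Grignard reagent, accelerated by Me3SiCl, should enter the butenolide anti to the C5 aryl group and so set C4 as S (4,5-trans), the magnesium reagent forming at C–Br and not at the hindered C–Cl bond.

Step 7
Reactants: 15 (4S,5R)-lactone; 12 5-bromo-2-chloro-1,3-bis(triisopropylsilyloxy)benzene
Product: 16 (3S,4S,5R)-5-[4-(benzyloxy)phenyl]-3,4-bis[4-chloro-3,5-bis(triisopropylsilyloxy)phenyl]oxolan-2-one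
Conditions: LiN(SiMe3)2, THF, −78 °C; ZnCl2; Pd(dba)2 (3 mol %), P(t-Bu)3 (3 mol %), 12, THF, 25 → 50 °C
Reagents that add atoms: none
Why: palladium-catalysed α-arylation of the lactone zinc enolate should join C3 to the aryl bromide, and the new acidic C3 centre settles trans to the C4 aryl group (3S) because the all-trans lactone is the thermodynamic epimer.

Step 8
Reactants: 16 (3S,4S,5R)-lactone; 1 1-(benzyloxy)-4-bromobenzene
Product: 19 (3S,4S,5R)-2,5-bis[4-(benzyloxy)phenyl]-3,4-bis[4-chloro-3,5-bis(triisopropylsilyloxy)phenyl]oxolan-2-ol (C2 epimers, in equilibrium with the hydroxy ketone), via 4-(benzyloxy)phenyllithium 17 (not isolated), via arylcerium dichloride 18 (not isolated)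
Conditions: 1, n-BuLi, THF, −78 °C; CeCl3, −78 °C; then 16, −78 °C; aq. NH4Cl
Reagents that add atoms: none
Why: the weakly basic organocerium reagent should add once to the lactone carbonyl instead of removing the acidic C3–H, and the tetrahedral alkoxide holds at −78 °C so that the cyclic hemiketal is obtained on work-up.

Step 9
Reactants: 19 cyclic hemiketal
Product: 20 (2S,3S,4S,5R)-2,5-bis[4-(benzyloxy)phenyl]-3,4-bis[4-chloro-3,5-bis(triisopropylsilyloxy)phenyl]oxolane
Conditions: Et3SiH (5 equiv), BF3·OEt2 (2 equiv), CH2Cl2, −78 °C; aq. NaHCO3 at −78 °C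
Reagents that add atoms: none
Why: ionisation to the 2-aryl oxocarbenium ion and silane hydride transfer anti to the adjacent C3 aryl group (reductive deoxygenation of a cyclic hemiketal, the known entry to 2,3-cis-2,5-cis tetrahydrofuran lignans) should set T-C2 as S with its aryl group cis to that on T-C3.

Step 10
Reactants: 20 tetrakis(silyl ether) of the core
Product: 21 5,5′-{(2S,3S,4S,5R)-2,5-bis[4-(benzyloxy)phenyl]oxolane-3,4-diyl}bis(2-chlorobenzene-1,3-diol)
Conditions: n-Bu4NF (4.4 equiv), AcOH (4.4 equiv), THF, 0 °C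
Reagents that add atoms: none
Why: buffered fluoride desilylation should free the four phenols while the benzyl ethers, the aryl chlorides and the benzylic ethers of ring T stay untouched.

Step 11
Reactants: 22 resveratrol
Product: 23 (E)-3,4′,5-tris(benzyloxy)stilbene
Conditions: BnBr, K2CO3, DMF, 50 °C
Reagents that add atoms: benzyl bromide, BrCc1ccccc1
Why: Williamson etherification of the three phenols leaves the E alkene unchanged.

Step 12
Reactants: 21 core tetraphenol; 23 (E)-3,4′,5-tris(benzyloxy)stilbene (2.4 equiv)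
Product: 24 bis-dihydrobenzofuran: target skeleton with chlorine on both D-C7, both D-C6 hydroxyls free and the other eight phenols as benzyl ethers; ring T (2S,3S,4S,5R), each ring D (2S,3S)
Conditions: undivided cell, graphite anode, Pt cathode, n-Bu4NBF4 (0.1 M), (CF3)2CHOH/CH2Cl2 (1:1), constant current (2 mA cm−2), 4.4 F per mol of 21, 0 °C
Reagents that add atoms: none
Why: Proposed new method: at the carbon anode stilbene 23, the most easily oxidised component in the fluorinated alcohol, should give a radical cation that the free ortho carbon of each 2-chlororesorcinol ring (next to one hydroxyl, para to the other) attacks at the alkene carbon bearing the 3,5-bis(benzyloxy)phenyl group, and a second electron loss leaves the 4-benzyloxybenzyl cation. The closest known reaction type is the anodic or photoredox oxidative [3+2] annulation of 4-alkoxyphenols with β-substituted electron-rich styrenes to trans-2-aryl-2,3-dihydrobenzofurans; a hindered resorcinol carbon, a 1,2-diarylethene and two annulations on one substrate go beyond it. Each ring D closes, after its C3–C3a bond has formed, by 5-exo-trig attack of the neighbouring phenol oxygen on that cation (O1–C2). D-C2 is set trans to D-C3 by the closure itself, the two aryl groups taking the anti arrangement as in the known cases, whereas D-C3 of each ring is set only by the adjoining T-C3 or T-C4 stereocentre, whose hydrogen should eclipse the reacting ortho carbon and leave the two faces of the arene unequally flanked; this facial control is the least secure element. Site selectivity on the resorcinol is secured by the chlorine on the carbon between the hydroxyls, which also shuts off a later annulation at D-C7, while alkene regiochemistry follows from the 4-benzyloxyphenyl group, the only one able to stabilise the cation. Chemoselectivity over further oxidation of the product phenols, and over a third annulation at the buttressed D-C5, rests on dosing the charge and limiting the stilbene.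

Step 13
Reactants: 24 bis-dihydrobenzofuran
Product: 25 CNP0270490.1 (target); ring T (2S,3S,4S,5R), each ring D (2S,3S)
Conditions: H2 (1 atm), 10% Pd/C, NaOAc (4 equiv), THF/MeOH, 25 °C
Reagents that add atoms: none
Why: heterogeneous palladium-catalysed hydrogenolysis should remove the eight benzyl ethers and, with acetate taking up the HCl, the two aryl chlorines (hydrodechlorination of 2-chlorophenols), while the hindered secondary benzylic C–O bonds of rings T and D cleave more slowly and the buffered medium leaves the acid-labile T-C2 centre unchanged.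

**Compound list**

1 | 1-(benzyloxy)-4-bromobenzene | Brc1ccc(OCc2ccccc2)cc1 | starting material
2 | succinic anhydride | O=C1CCC(=O)O1 | starting material
3 | 4-(benzyloxy)phenylmagnesium bromide (not isolated) | Br[Mg]c1ccc(OCc2ccccc2)cc1 | intermediate
4 | 4-[4-(benzyloxy)phenyl]-4-oxobutanoic acid | OC(=O)CCC(=O)c1ccc(OCc2ccccc2)cc1 | intermediate
5 | (4R)-4-[4-(benzyloxy)phenyl]-4-hydroxybutanoic acid (not isolated) | OC(=O)CC[C@@H](O)c1ccc(OCc2ccccc2)cc1 | intermediate
6 | (5R)-5-[4-(benzyloxy)phenyl]oxolan-2-one | O=C1CC[C@H](c2ccc(OCc3ccccc3)cc2)O1 | intermediate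
7 | (5R)-5-[4-(benzyloxy)phenyl]-3-(phenylselanyl)oxolan-2-one, C3 epimers (not isolated) | O=C1C([Se]c2ccccc2)C[C@H](c2ccc(OCc3ccccc3)cc2)O1 | intermediate
8 | (5R)-5-[4-(benzyloxy)phenyl]furan-2(5H)-one | O=C1C=C[C@H](c2ccc(OCc3ccccc3)cc2)O1 | intermediate
9 | 2-chlororesorcinol | Oc1cccc(O)c1Cl | starting material
10 | 2-chloro-1,3-bis(triisopropylsilyloxy)benzene | Clc1c(O[Si](C(C)C)(C(C)C)C(C)C)cccc1O[Si](C(C)C)(C(C)C)C(C)C | intermediate
11 | 2-[4-chloro-3,5-bis(triisopropylsilyloxy)phenyl]-4,4,5,5-tetramethyl-1,3,2-dioxaborolane (not isolated) | CC1(C)OB(OC1(C)C)c1cc(O[Si](C(C)C)(C(C)C)C(C)C)c(Cl)c(O[Si](C(C)C)(C(C)C)C(C)C)c1 | intermediate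
12 | 5-bromo-2-chloro-1,3-bis(triisopropylsilyloxy)benzene | Brc1cc(O[Si](C(C)C)(C(C)C)C(C)C)c(Cl)c(O[Si](C(C)C)(C(C)C)C(C)C)c1 | intermediate
13 | [4-chloro-3,5-bis(triisopropylsilyloxy)phenyl]magnesium bromide (not isolated) | Br[Mg]c1cc(O[Si](C(C)C)(C(C)C)C(C)C)c(Cl)c(O[Si](C(C)C)(C(C)C)C(C)C)c1 | intermediate
14 | (4S,5R)-5-[4-(benzyloxy)phenyl]-4-[4-chloro-3,5-bis(triisopropylsilyloxy)phenyl]-2-(trimethylsilyloxy)-4,5-dihydrofuran (not isolated) | C[Si](C)(C)OC1=C[C@@H](c2cc(O[Si](C(C)C)(C(C)C)C(C)C)c(Cl)c(O[Si](C(C)C)(C(C)C)C(C)C)c2)[C@H](c2ccc(OCc3ccccc3)cc2)O1 | intermediate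
15 | (4S,5R)-5-[4-(benzyloxy)phenyl]-4-[4-chloro-3,5-bis(triisopropylsilyloxy)phenyl]oxolan-2-one | O=C1C[C@@H](c2cc(O[Si](C(C)C)(C(C)C)C(C)C)c(Cl)c(O[Si](C(C)C)(C(C)C)C(C)C)c2)[C@H](c2ccc(OCc3ccccc3)cc2)O1 | intermediate
16 | (3S,4S,5R)-5-[4-(benzyloxy)phenyl]-3,4-bis[4-chloro-3,5-bis(triisopropylsilyloxy)phenyl]oxolan-2-one | O=C1[C@H](c2cc(O[Si](C(C)C)(C(C)C)C(C)C)c(Cl)c(O[Si](C(C)C)(C(C)C)C(C)C)c2)[C@@H](c2cc(O[Si](C(C)C)(C(C)C)C(C)C)c(Cl)c(O[Si](C(C)C)(C(C)C)C(C)C)c2)[C@H](c2ccc(OCc3ccccc3)cc2)O1 | intermediate
17 | 4-(benzyloxy)phenyllithium (not isolated) | [Li]c1ccc(OCc2ccccc2)cc1 | intermediate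
18 | [4-(benzyloxy)phenyl]cerium dichloride (not isolated) | Cl[Ce](Cl)c1ccc(OCc2ccccc2)cc1 | intermediate
19 | (3S,4S,5R)-2,5-bis[4-(benzyloxy)phenyl]-3,4-bis[4-chloro-3,5-bis(triisopropylsilyloxy)phenyl]oxolan-2-ol, C2 epimers | OC1(c2ccc(OCc3ccccc3)cc2)[C@H](c2cc(O[Si](C(C)C)(C(C)C)C(C)C)c(Cl)c(O[Si](C(C)C)(C(C)C)C(C)C)c2)[C@@H](c2cc(O[Si](C(C)C)(C(C)C)C(C)C)c(Cl)c(O[Si](C(C)C)(C(C)C)C(C)C)c2)[C@H](c2ccc(OCc3ccccc3)cc2)O1 | intermediate
20 | (2S,3S,4S,5R)-2,5-bis[4-(benzyloxy)phenyl]-3,4-bis[4-chloro-3,5-bis(triisopropylsilyloxy)phenyl]oxolane | [C@@H]1(c2ccc(OCc3ccccc3)cc2)[C@H](c2cc(O[Si](C(C)C)(C(C)C)C(C)C)c(Cl)c(O[Si](C(C)C)(C(C)C)C(C)C)c2)[C@@H](c2cc(O[Si](C(C)C)(C(C)C)C(C)C)c(Cl)c(O[Si](C(C)C)(C(C)C)C(C)C)c2)[C@H](c2ccc(OCc3ccccc3)cc2)O1 | intermediate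
21 | 5,5′-{(2S,3S,4S,5R)-2,5-bis[4-(benzyloxy)phenyl]oxolane-3,4-diyl}bis(2-chlorobenzene-1,3-diol) | [C@@H]1(c2ccc(OCc3ccccc3)cc2)[C@H](c2cc(O)c(Cl)c(O)c2)[C@@H](c2cc(O)c(Cl)c(O)c2)[C@H](c2ccc(OCc3ccccc3)cc2)O1 | intermediate
22 | resveratrol | Oc1ccc(/C=C/c2cc(O)cc(O)c2)cc1 | starting material
23 | (E)-3,4′,5-tris(benzyloxy)stilbene | C(Oc1ccc(/C=C/c2cc(OCc3ccccc3)cc(OCc3ccccc3)c2)cc1)c1ccccc1 | intermediate
24 | 7,7′-dichloro octabenzyl ether of the target with both D-C6 hydroxyls free; ring T (2S,3S,4S,5R), rings D (2S,3S) | O(Cc1ccccc1)c1ccc([C@H]2Oc3c(Cl)c(O)cc([C@@H]4[C@@H](c5cc(O)c(Cl)c6c5[C@H](c5cc(OCc7ccccc7)cc(OCc7ccccc7)c5)[C@@H](c5ccc(OCc7ccccc7)cc5)O6)[C@H](c5ccc(OCc6ccccc6)cc5)O[C@@H]4c4ccc(OCc5ccccc5)cc4)c3[C@@H]2c2cc(OCc3ccccc3)cc(OCc3ccccc3)c2)cc1 | intermediate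
25 | CNP0270490.1; ring T (2S,3S,4S,5R), rings D (2S,3S) | Oc1ccc([C@H]2Oc3cc(O)cc([C@@H]4[C@@H](c5cc(O)cc6c5[C@H](c5cc(O)cc(O)c5)[C@@H](c5ccc(O)cc5)O6)[C@H](c5ccc(O)cc5)O[C@@H]4c4ccc(O)cc4)c3[C@@H]2c2cc(O)cc(O)c2)cc1 | target

**Step count and risks**

Total step count: 13. Longest linear sequence: 10 steps (1, 2, 3, 6, 7, 8, 9, 10, 12, 13).

The three steps most likely to fail:

Step 12. Carbon–carbon bond formation at the hindered ortho carbon may be too slow, so that the stilbene radical cation dimerises or is captured at phenol oxygen. Facial selectivity at D-C3 in either ring may be poor and give diastereomer mixtures, and the phenolic product may be oxidised further. The fallback uses known polar chemistry in place of oxidation and sets out from 21. A three-component condensation with 3,5-bis(benzyloxy)benzaldehyde and sodium 4-methylbenzenesulfinate in aqueous formic acid at room temperature should alkylate the same free ortho carbon of each chlororesorcinol ring and give the bis[aryl(tosyl)methyl]phenol F1. With Cs2CO3, each ring of F1 loses sulfinate to a quinone methide, which undergoes the known [4+1] annulation with the ylide of (4-benzyloxybenzyl)dimethylsulfonium bromide F2 (from 4-(benzyloxy)benzyl bromide and dimethyl sulfide). The ylide carbon becomes D-C2 and the ring closes trans, and the route is rejoined at 24.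

Step 6. The basic organometallic reagent may remove the acidic C5 hydrogen of the butenolide (reversible passage through the achiral 2-silyloxyfuran), which would erode enantiomeric purity, and anti addition may be incomplete. The fallback replaces the basic copper–magnesium reagent by a boron nucleophile in acid; it sets out from 8 and from boronate 11, which is then isolated after the borylation stage of step 5. NaIO4/NH4OAc in aqueous acetone should cleave the pinacol ester to [4-chloro-3,5-bis(triisopropylsilyloxy)phenyl]boronic acid F3. Pd(OAc)2 with 2,2′-bipyridine in AcOH/THF/H2O at 40 °C should then transfer its aryl group to 8 (aryl–palladium insertion anti to the C5 aryl group, then protonolysis of the palladium enolate) in a medium in which the C5 hydrogen is not removed, and the route is rejoined at 15.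

Step 13. The C–Cl bonds may need prolonged reaction, and under it the benzylic C–O bonds of rings D or T may be cleaved; alternatively dechlorination may stay incomplete. The fallback separates the two tasks and sets out from 24. (IPr)Pd(allyl)Cl with NaOt-Bu in i-PrOH at 60 °C (zerovalent palladium, the alkoxide as hydride donor) should remove only the two chlorines and give the octabenzyl ether F4. Catalytic transfer hydrogenolysis (10% Pd/C, 1,4-cyclohexadiene, EtOAc/EtOH, 25 °C), in which no acid forms, should then take off the benzyl groups and arrive at 25.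

**Further compounds**

F1 | step 12 | 5,5′-{(2S,3S,4S,5R)-2,5-bis[4-(benzyloxy)phenyl]oxolane-3,4-diyl}bis{4-[[3,5-bis(benzyloxy)phenyl](4-methylbenzenesulfonyl)methyl]-2-chlorobenzene-1,3-diol}, sulfonyl-bearing carbons as epimers | [C@@H]1(c2ccc(OCc3ccccc3)cc2)[C@H](c2cc(O)c(Cl)c(O)c2C(c2cc(OCc3ccccc3)cc(OCc3ccccc3)c2)S(=O)(=O)c2ccc(C)cc2)[C@@H](c2cc(O)c(Cl)c(O)c2C(c2cc(OCc3ccccc3)cc(OCc3ccccc3)c2)S(=O)(=O)c2ccc(C)cc2)[C@H](c2ccc(OCc3ccccc3)cc2)O1
F2 | step 12 | (4-benzyloxybenzyl)dimethylsulfonium bromide | C[S+](C)Cc1ccc(OCc2ccccc2)cc1.[Br-]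
F3 | step 6 | [4-chloro-3,5-bis(triisopropylsilyloxy)phenyl]boronic acid | OB(O)c1cc(O[Si](C(C)C)(C(C)C)C(C)C)c(Cl)c(O[Si](C(C)C)(C(C)C)C(C)C)c1
F4 | step 13 | octabenzyl ether of the target with both D-C6 hydroxyls free (24 without chlorine); ring T (2S,3S,4S,5R), rings D (2S,3S) | O(Cc1ccccc1)c1ccc([C@H]2Oc3cc(O)cc([C@@H]4[C@@H](c5cc(O)cc6c5[C@H](c5cc(OCc7ccccc7)cc(OCc7ccccc7)c5)[C@@H](c5ccc(OCc7ccccc7)cc5)O6)[C@H](c5ccc(OCc6ccccc6)cc5)O[C@@H]4c4ccc(OCc5ccccc5)cc4)c3[C@@H]2c2cc(OCc3ccccc3)cc(OCc3ccccc3)c2)cc1
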